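## Analysis of the target

The target (C41H52O5) is a chromane-2,4-dione: benzo ring A is fused to ring B (O1–C2(=O)–C3–C4(=O)–C4a–C8a). Its fully substituted C3 carries a (2E,6E)-farnesyl group (C1''–C12'') and a C17 chain (C1'–C17') with a C3' ketone conjugated to the C4'–C7' diyne, a C8' carbinol and a 9'Z olefin.

There are two stereocentres, C3 (S) and C8' (S). Eight bonds and a rigid diyne rod lie between them, so neither can direct the other; both need reagent control, and C3 epimers will be hard to separate.

C3 is the hard centre. Both carbon arms are unbranched over their first two atoms and both flanks are carbonyls (lactone C2, aryl ketone C4), so it can only be set by telling the two edges of a flat 1,3-dicarbonyl apart.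

Ring B is a non-enolisable β-keto aryl lactone. Nucleophiles open it at C2 or C4, base expels its pKa-4 enolate by retro-Michael cleavage of C3–C1', and a hydroxyl at C3' would translactonise onto C2.

The diynone is a strong conjugate acceptor, the C8' carbinol is allylic and propargylic at once, the 9'Z olefin isomerises easily, and the farnesyl triene cyclises in acid.

The feature the plan uses: without the farnesyl group, ring B is the aromatic 2-pyranone enol of a 4-hydroxycoumarin with a nucleophilic C3, and C3–C1'' is an allylic bond. Forming that one bond last, by enantioselective dearomative allylation, creates the quaternary stereocentre, joins a C26 and a C15 fragment, and leaves the fragile dione for the final flask.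

## Retrosynthetic reasoning

**C3–C1'' (22 to 18 and 20).** The bond between the quaternary carbon and the farnesyl CH2 is cut. This re-aromatises ring B and removes the C3 stereocentre, so 18 is a flat, acidic, robust hydroxycoumarin that already holds the whole polyacetylene chain, and 20 is an allylic carbonate one step from a commercial alcohol. The forward step must alkylate C3 of the enolate of 18 at the primary terminus of a farnesyl–palladium complex, on one face, under conditions with no external base. It is cut here and not at C3–C1' because an allyl–metal electrophile can sit in a chiral ligand pocket, whereas a terminal vinyl ketone gives a catalyst little to hold, and because this order brings the dione into existence only in the last step.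

**C3'–C4' (18 to 5 and 14).** The acyl–alkynyl bond of the ynone is cut to give the N-methoxy-N-methyl amide 5 and the terminal diyne carbinol 14. Both partners protect themselves as anions in the forward step: the hydroxycoumarin as enolate 15, the carbinol as the alkoxide in 16. Adduct 17 keeps the ketone masked until the quench, so no protecting group is needed. Joining C1'–C3 by conjugate addition to a preformed vinyl diynyl ketone was not chosen, since such an acceptor has three electrophilic carbons.

**Amide, oxidation level and C3–C1' (5 to 4 to 3 to 1 and 2).** The amide comes from aminolysis of enol lactone 4, which is an activated ester by construction. Lactone 4 is lactol 3 one oxidation level up, and 3 is the conjugate adduct of 1 and 2. The C3–C1' bond is therefore made on the simplest partners, where no stereocentre and no competing acceptor site exist.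

**C4–C5 of the diynol (14 to 13 to 8 and 11).** The carbinol–alkyne bond is cut so that the C8' stereocentre comes from a catalytic enantioselective addition of diyne 11 to Z-enal 8. The silyl cap of 13 keeps the diyne stable until it is needed. Enal 8 comes from 7 and alkynol 6; the Z-olefin is made by semihydrogenation at the only point where no other alkyne is present. Diyne 11 comes from the commercial bis-silyl diyne 9 through acetylide 10.

**Carbonate (20 to 19).** The carbonate is made from commercial (2E,6E)-farnesol 19, which brings both trisubstituted olefins in the correct geometry.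

## Alternatives that were turned down

**Alternative 1:** the textbook, biomimetic cut of C3–C1'. The forward key step is a Michael addition of ferulenol A1 (3-farnesyl-4-hydroxycoumarin) to the vinyl terminus of falcarinolone A2.
- A2 has three electrophilic carbons (C1 of the vinyl group, C5 and C7 of the diynone), and any amine, phosphine or alkoxide catalyst that activates the reaction will itself add to the ynone.
- No stereocentre forms on the acceptor, so C3 depends on face selection of a flat tetrasubstituted enolate toward an unsubstituted vinyl ketone.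
- The adduct is a 1,5-dicarbonyl whose leaving group is a pKa-4 enolate. Under the catalysts needed it can revert by retro-Michael cleavage, so C3 would drift to an epimer mixture.
- The step count is similar to the chosen route, but the stereochemical problem stays unsolved.

**Alternative 2:** single-atom insertion. The Cs-symmetric 2,2-disubstituted indane-1,3-dione A3 would be desymmetrised by an enantioselective Baeyer–Villiger oxidation that inserts oxygen between one of the two enantiotopic carbonyls and ring A. This is attractive because A3 needs only two plain alkylations and no asymmetric C–C bond formation.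
- In the Criegee intermediate the quaternary C2 competes with an electron-poor ortho-acyl aryl group for migration. Migration of C2 is expected and would give the isochromane-1,4-dione A4, with oxygen on the quaternary carbon.
- Peroxide oxidants would epoxidise three trisubstituted olefins and add to the diynone.
- The chains cannot be added after the oxidation, because the stereocentre only exists once both are present.

**Alternative 3:** a [3,3] shift. The tertiary allyl enol ether A5 (the 4-O-nerolidyl ether of the chain-bearing coumarin) would undergo Claisen rearrangement, moving C1'' to C3 with chirality transfer from the nerolidyl carbinol carbon.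
- A5 is a tertiary allylic ether of a pKa-4 enol. It cannot be made by O-alkylation and would ionise readily.
- The chair transition state must choose between a methyl group and the homoprenyl chain in the pseudo-equatorial position. That difference is small, so a 2''E/2''Z mixture is expected.
- The E and Z products arise with opposite C3 configuration, so geometric leakage is also stereochemical leakage.
- It needs enantiopure nerolidol and heating of a diynone, and costs more steps.

Key step: step 11

Assumption (remark on the chemistry): the sense of induction in steps 7 and 11 cannot be predicted with certainty for these substrates. The (S,S)-ligand in step 7 (Re-face delivery, by analogy with related zinc–ProPhenol additions) and the (R,R)-diphosphine in step 11 are written provisionally, both ligands are available in either mirror-image form, and the antipode is used if the first run shows the opposite sense. Compound 18 is drawn open although it should rest largely as its cyclic hemiketal tautomer.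

## Route

Step 1
Reactants: 1 4-hydroxycoumarin; 2 acrolein
Product: 3 2-hydroxy-3,4-dihydro-2H,5H-pyrano[3,2-c]chromen-5-one (racemic lactol)
Conditions: acrolein (1.3 equiv), Et3N (5 mol%), MeCN, 0 °C to rt
Reagents that add atoms: none
Why: Michael addition of the nucleophilic C3 of the vinylogous acid 1 to the enal, then closure of the 4-OH onto the aldehyde; this tandem conjugate addition–hemiacetalisation is the standard behaviour of 1 toward enals and enones, and the ring closure ties up the enol so that C3 is not alkylated twice. The hemiacetal stereocentre is racemic and is removed in step 2.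

Step 2
Reactants: 3 2-hydroxy-3,4-dihydro-2H,5H-pyrano[3,2-c]chromen-5-one
Product: 4 3,4-dihydro-2H,5H-pyrano[3,2-c]chromene-2,5-dione
Conditions: TEMPO (10 mol%), PhI(OAc)2 (1.2 equiv), CH2Cl2, rt
Reagents that add atoms: none
Why: Oxoammonium oxidation of a lactol to the lactone under neutral conditions, which should leave the vinylogous carbonate of the coumarin untouched. The product is an enol lactone, an internally activated acyl donor.

Step 3
Reactants: 4 3,4-dihydro-2H,5H-pyrano[3,2-c]chromene-2,5-dione
Product: 5 3-(4-hydroxy-2-oxo-2H-chromen-3-yl)-N-methoxy-N-methylpropanamide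
Conditions: MeNH(OMe)·HCl (1.3 equiv), i-Pr2NEt (1.4 equiv), CH2Cl2, 0 °C to rt; wash with 1 M HCl
Reagents that add atoms: N,O-dimethylhydroxylamine hydrochloride, CNOC.Cl
Why: Aminolysis of the enol ester: the amine should attack the C2 carbonyl of the new ring, whose leaving group is the pKa-4 coumarin enolate, and not the far less electrophilic coumarin C5 carbonyl. This gives the N-methoxy-N-methyl amide and frees the 4-hydroxycoumarin without a coupling reagent.

Step 4
Reactants: 6 dec-2-yn-1-ol
Product: 7 (2Z)-dec-2-en-1-ol
Conditions: H2 (1 atm), Pd/CaCO3 poisoned with Pb(OAc)2, quinoline, EtOAc, rt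
Reagents that add atoms: none
Why: Semihydrogenation on the poisoned palladium surface adds hydrogen syn and should give the Z-olefin; it is placed here because this is the only point of the route at which no other alkyne is present.

Step 5
Reactants: 7 (2Z)-dec-2-en-1-ol
Product: 8 (2Z)-dec-2-enal
Conditions: TEMPO (10 mol%), PhI(OAc)2 (1.1 equiv), CH2Cl2, 0 °C to rt; used at once
Reagents that add atoms: none
Why: Oxoammonium oxidation of a primary allylic alcohol stops at the aldehyde and is known to keep the Z-geometry of allylic alcohols. The enal is used without storage to avoid Z to E isomerisation.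

Step 6
Reactants: 9 1,4-bis(trimethylsilyl)buta-1,3-diyne
Product: 11 (trimethylsilyl)buta-1,3-diyne, via lithium 4-(trimethylsilyl)buta-1,3-diyn-1-ide 10 (not isolated)
Conditions: MeLi·LiBr (1.05 equiv), Et2O, 0 °C to rt; cold 1 M HCl; kept as a toluene solution
Reagents that add atoms: none
Why: Selective mono-desilylation: one equivalent of MeLi·LiBr cleaves a single C(sp)–Si bond, and the negative charge of acetylide 10 protects the second silyl group. Protonation gives the volatile terminal diyne, which is handled only in solution.

Step 7
Reactants: 8 (2Z)-dec-2-enal; 11 (trimethylsilyl)buta-1,3-diyne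
Product: 13 (5S,6Z)-1-(trimethylsilyl)tetradec-6-ene-1,3-diyn-5-ol, via methyl[4-(trimethylsilyl)buta-1,3-diyn-1-yl]zinc 12 (not isolated)
Conditions: 11 (2.5 equiv), Me2Zn (2.6 equiv), (S,S)-ProPhenol (20 mol%), Ph3P=O (40 mol%), toluene, 0 to 4 °C; then 8; sat. aq. NH4Cl
Reagents that add atoms: none
Why: Zinc–ProPhenol catalysed enantioselective alkynylation of an α,β-unsaturated aldehyde with a terminal 1,3-diyne: Me2Zn metalates 11 to 12, and the dinuclear zinc catalyst holds aldehyde and alkynyl group on neighbouring zinc atoms and delivers the alkynyl group to one carbonyl face. Delivery to the Re face of 8 sets C5 as S (the future C8'); the mild Lewis acidity and the absence of free amine should keep the Z-olefin intact.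

Step 8
Reactants: 13 (5S,6Z)-1-(trimethylsilyl)tetradec-6-ene-1,3-diyn-5-ol
Product: 14 (5S,6Z)-tetradec-6-ene-1,3-diyn-5-ol
Conditions: K2CO3 (0.2 equiv), MeOH, 0 °C; kept as a cold THF solution
Reagents that add atoms: none
Why: Methanolysis of the C(sp)–Si bond with catalytic carbonate; the carbinol C–H is not acidic enough to epimerise under these conditions. The terminal diyne is kept cold and in solution because it oligomerises when neat.

Step 9
Reactants: 5 3-(4-hydroxy-2-oxo-2H-chromen-3-yl)-N-methoxy-N-methylpropanamide; 14 (5S,6Z)-tetradec-6-ene-1,3-diyn-5-ol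
Product: 18 4-hydroxy-3-[(8S,9Z)-8-hydroxy-3-oxoheptadec-9-ene-4,6-diyn-1-yl]-2H-chromen-2-one, via lithium enolate of the amide 15 (not isolated), via dilithium alkoxide acetylide 16 (not isolated), via trilithium tetrahedral adduct 17 (not isolated)
Conditions: 5, LiN(SiMe3)2 (1.05 equiv), THF, −78 °C; 14 (1.3 equiv), n-BuLi (2.6 equiv), THF, −78 °C; combine, −78 to −20 °C; inverse quench into cold 1 M HCl
Reagents that add atoms: none
Why: Ketone synthesis from an N-methoxy-N-methyl amide with both partners protected as their anions: enolate 15 is inert to nucleophiles, alkoxide acetylide 16 needs no protecting group on the carbinol, and the chelated adduct 17 keeps the ketone masked until the quench. The inverse quench into cold acid should protonate the released N,O-dimethylhydroxylamine before it can add to the diynone; 18 should rest mainly as its cyclic hemiketal, which shields both the enol and the ynone.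

Step 10
Reactants: 19 (2E,6E)-farnesol
Product: 20 tert-butyl (2E,6E)-3,7,11-trimethyldodeca-2,6,10-trien-1-yl carbonate
Conditions: Boc2O (1.3 equiv), Bu4NHSO4 (5 mol%), 30% aq. NaOH, CH2Cl2, 0 °C to rt
Reagents that add atoms: di-tert-butyl dicarbonate, CC(C)(C)OC(=O)OC(=O)OC(C)(C)C
Why: Phase-transfer acylation of the allylic alkoxide gives the allyl tert-butyl carbonate without touching the olefin geometry. The tert-butyl carbonate is chosen because its leaving group ends as non-nucleophilic tert-butoxide.

Step 11
Reactants: 18 4-hydroxy-3-[(8S,9Z)-8-hydroxy-3-oxoheptadec-9-ene-4,6-diyn-1-yl]-2H-chromen-2-one; 20 tert-butyl (2E,6E)-3,7,11-trimethyldodeca-2,6,10-trien-1-yl carbonate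
Product: 22 (3S)-3-[(8S,9Z)-8-hydroxy-3-oxoheptadec-9-ene-4,6-diyn-1-yl]-3-[(2E,6E)-3,7,11-trimethyldodeca-2,6,10-trien-1-yl]chromane-2,4-dione (the target), via farnesylpalladium enolate ion pair 21 (not isolated)
Conditions: Pd2(dba)3·CHCl3 (2.5 mol%), (R,R)-DACH-phenyl ligand N,N'-[(1R,2R)-cyclohexane-1,2-diyl]bis[2-(diphenylphosphino)benzamide] (7.5 mol%), 20 (0.95 equiv), degassed CH2Cl2, 0 °C to rt, dark
Reagents that add atoms: none
Why: Zerovalent palladium on the chiral diphosphine ionises 20 to a cationic η3-farnesyl complex, carbon dioxide and tert-butoxide; the alkoxide is quenched at once by 18 (pKa about 4 in its open form), so the only base present is the enolate inside ion pair 21, whose C3 attacks the unsubstituted allyl terminus from outside the metal to give 22 and return the catalyst. The closest known reaction type is the palladium-catalysed asymmetric allylic alkylation of prochiral stabilised nucleophiles to quaternary centres, both in its dearomative form on hydroxyarenes and with linear prenyl-type electrophiles; racemic C3-allylation of 3-alkyl-4-hydroxycoumarins under zerovalent palladium forms the same bond on the same ring. No ring is closed: ring B is dearomatised from a 2-pyranone enol to the 2,4-dione. The C3 stereocentre is set by the ligand pocket, which fixes how the flat enolate (benzo edge against lactone-oxygen edge) lies over the allyl terminus; C8' is eight bonds away and should not interfere, so the diastereoselectivity should equal the catalyst's enantioface selectivity. C- over O-allylation is secured by reversibility, because a 4-farnesyloxycoumarin is an allyl ester of a pKa-4 acid, re-ionises and is funnelled to the C-allyl product. Linear attack is secured because branched attack would join two fully substituted carbons, and the 2''E geometry should hold because scrambling would need a tertiary σ-allyl palladium. The C8' hydroxyl (pKa about 13) is not deprotonated without external base, the short life of the enolate protects the diynone, and with 20 as the limiting reagent no alkoxide outlives the acid; surplus 18 is removed by bicarbonate extraction.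

## Compound list

1 | 4-hydroxycoumarin (4-hydroxy-2H-chromen-2-one) | OC1=CC(=O)Oc2ccccc12 | starting material
2 | acrolein (prop-2-enal) | C=CC=O | starting material
3 | 2-hydroxy-3,4-dihydro-2H,5H-pyrano[3,2-c]chromen-5-one (racemic lactol) | OC1CCC2=C(O1)c1ccccc1OC2=O | intermediate
4 | 3,4-dihydro-2H,5H-pyrano[3,2-c]chromene-2,5-dione | O=C1CCC2=C(O1)c1ccccc1OC2=O | intermediate
5 | 3-(4-hydroxy-2-oxo-2H-chromen-3-yl)-N-methoxy-N-methylpropanamide | CON(C)C(=O)CCC1=C(O)c2ccccc2OC1=O | intermediate
6 | dec-2-yn-1-ol | CCCCCCCC#CCO | starting material
7 | (2Z)-dec-2-en-1-ol | CCCCCCC/C=C\CO | intermediate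
8 | (2Z)-dec-2-enal | CCCCCCC/C=C\C=O | intermediate
9 | 1,4-bis(trimethylsilyl)buta-1,3-diyne | C[Si](C)(C)C#CC#C[Si](C)(C)C | starting material
10 | lithium 4-(trimethylsilyl)buta-1,3-diyn-1-ide (not isolated) | [Li+].[C-]#CC#C[Si](C)(C)C | intermediate
11 | (trimethylsilyl)buta-1,3-diyne | C#CC#C[Si](C)(C)C | intermediate
12 | methyl[4-(trimethylsilyl)buta-1,3-diyn-1-yl]zinc (not isolated) | C[Zn]C#CC#C[Si](C)(C)C | intermediate
13 | (5S,6Z)-1-(trimethylsilyl)tetradec-6-ene-1,3-diyn-5-ol | CCCCCCC/C=C\[C@H](O)C#CC#C[Si](C)(C)C | intermediate
14 | (5S,6Z)-tetradec-6-ene-1,3-diyn-5-ol | CCCCCCC/C=C\[C@H](O)C#CC#C | intermediate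
15 | lithium enolate of amide 5 (not isolated) | [Li+].CON(C)C(=O)CCC1=C([O-])c2ccccc2OC1=O | intermediate
16 | dilithium alkoxide acetylide of 14 (not isolated) | [Li+].[Li+].CCCCCCC/C=C\[C@H]([O-])C#CC#[C-] | intermediate
17 | trilithium tetrahedral adduct of 15 and 16 (not isolated; new carbon unassigned) | [Li+].[Li+].[Li+].CCCCCCC/C=C\[C@H]([O-])C#CC#CC([O-])(CCC1=C([O-])c2ccccc2OC1=O)N(C)OC | intermediate
18 | 4-hydroxy-3-[(8S,9Z)-8-hydroxy-3-oxoheptadec-9-ene-4,6-diyn-1-yl]-2H-chromen-2-one (open form; cyclic hemiketal tautomer expected) | CCCCCCC/C=C\[C@H](O)C#CC#CC(=O)CCC1=C(O)c2ccccc2OC1=O | intermediate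
19 | (2E,6E)-farnesol | CC(C)=CCC/C(C)=C/CC/C(C)=C/CO | starting material
20 | tert-butyl (2E,6E)-3,7,11-trimethyldodeca-2,6,10-trien-1-yl carbonate | CC(C)=CCC/C(C)=C/CC/C(C)=C/COC(=O)OC(C)(C)C | intermediate
21 | ion pair of the enolate of 18 and the (η3-farnesyl)palladium cation (not isolated; diphosphine omitted, allyl drawn in its η1 form) | CCCCCCC/C=C\[C@H](O)C#CC#CC(=O)CCC1=C([O-])c2ccccc2OC1=O.CC(C)=CCC/C(C)=C/CC/C(C)=C/C[Pd+] | intermediate
22 | (3S)-3-[(8S,9Z)-8-hydroxy-3-oxoheptadec-9-ene-4,6-diyn-1-yl]-3-[(2E,6E)-3,7,11-trimethyldodeca-2,6,10-trien-1-yl]chromane-2,4-dione | CCCCCCC/C=C\[C@H](O)C#CC#CC(=O)CC[C@@]1(C/C=C(\C)CC/C=C(\C)CCC=C(C)C)C(=O)Oc2ccccc2C1=O | target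

## Step count and least certain steps

Total: 11 steps. Longest linear sequence: 6 steps (steps 4, 5, 7, 8, 9, 11).

**Step 11 (key step).** Three things are most likely to go wrong.
- Conjugate addition of the transient C3 enolate to C5' of the diynone (a 6-endo closure through the two-carbon tether) could compete with allylation.
- Incomplete enantioface selection would appear here as the C3 epimer, which is hard to remove.
- Part of the 2''E geometry could be lost in the allyl complex.

Fallback: the quaternary centre is set before any ynone exists, and the chain is attached without ever placing a hydroxyl at C3'. It sets out from 3, 14 and 20 and comes back at 22.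
- Lactol 3 is allylated with 20 under the palladium conditions of step 11. The lactol opens on deprotonation and should give the aldehyde (3S)-3-(3-oxopropyl)-3-[(2E,6E)-farnesyl]chromane-2,4-dione F1. F1 is a mixture of enantiomers only, which can be brought to one enantiomer by preparative chromatography on a chiral phase.
- Pinnick oxidation (NaClO2, NaH2PO4, excess 2-methylbut-2-ene) should give the acid 3-[(3S)-3-farnesyl-2,4-dioxochroman-3-yl]propanoic acid F2.
- 1-Chloro-N,N,2-trimethylprop-1-en-1-amine should convert F2 under neutral conditions into the acid chloride 3-[(3S)-3-farnesyl-2,4-dioxochroman-3-yl]propanoyl chloride F3.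
- In parallel, 14 is silylated (TBSCl, imidazole, DMF) to (5S,6Z)-5-(tert-butyldimethylsilyloxy)tetradec-6-ene-1,3-diyne F4.
- Acyl Sonogashira coupling of F3 with F4 (PdCl2(PPh3)2, CuI, Et3N, THF, rt) should give the silyl ether of the target, (3S)-3-[(8S,9Z)-8-(tert-butyldimethylsilyloxy)-3-oxoheptadec-9-ene-4,6-diyn-1-yl]-3-[(2E,6E)-farnesyl]chromane-2,4-dione F5.
- HF·pyridine in THF/pyridine frees the C8' hydroxyl and gives 22.

**Step 9.** The released N,O-dimethylhydroxylamine may add to the diynone if the quench is not cold and acidic enough, and the polyanionic lithium salts may aggregate and react slowly.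

Fallback: the ynone is made by oxidation instead of acyl substitution. It sets out from 3 and the silyl ether F4 of the fallback to step 11 and comes back at 18.
- 3 is opened with LiN(SiMe3)2 to its lithium enolate aldehyde and treated with the lithium acetylide of F4 (n-BuLi, THF, −78 °C). This should give the C3'-epimeric alcohols 4-hydroxy-3-[(8S,9Z)-8-(tert-butyldimethylsilyloxy)-3-hydroxyheptadec-9-ene-4,6-diyn-1-yl]-2H-chromen-2-one F6.
- MnO2 in CH2Cl2 oxidises the only free propargylic alcohol to 4-hydroxy-3-[(8S,9Z)-8-(tert-butyldimethylsilyloxy)-3-oxoheptadec-9-ene-4,6-diyn-1-yl]-2H-chromen-2-one F7.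
- HF·pyridine gives 18.

**Step 7.** The Z-enal may isomerise to the E-enal under the zinc alkoxide conditions, facial selectivity may be lower for a Z-enal than for the usual E-enals, and the sense of induction is assumed.

Fallback: the stereocentre is set by reduction instead of addition. It sets out from 8 and 9 and comes back at 13.
- Acetylide 10, generated from 9, is added to 8 at −78 °C to give the racemic carbinol (6Z)-1-(trimethylsilyl)tetradec-6-ene-1,3-diyn-5-ol F8.
- MnO2 gives the ketone (6Z)-1-(trimethylsilyl)tetradec-6-ene-1,3-diyn-5-one F9.
- (S)-Alpine-Borane (B-isopinocampheyl-9-borabicyclo[3.3.1]nonane from (−)-α-pinene) reduces the ynone with the alkynyl group as the small substituent. By the established model this should give the S-carbinol 13.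

**Step 8.** The terminal diyne may oligomerise during concentration or storage.

Fallback: the terminal diyne is never isolated. It sets out from 13 and comes back at 16. Compound 13 is treated with n-BuLi (1 equiv, alkoxide) and then MeLi·LiBr (1.1 equiv), which cleaves the C(sp)–Si bond as in step 6 and should give 16 directly; 16 is used in step 9 as written.

## Further compounds

F1 | step 11 | (3S)-3-(3-oxopropyl)-3-[(2E,6E)-3,7,11-trimethyldodeca-2,6,10-trien-1-yl]chromane-2,4-dione | O=CCC[C@@]1(C/C=C(\C)CC/C=C(\C)CCC=C(C)C)C(=O)Oc2ccccc2C1=O
F2 | step 11 | 3-[(3S)-2,4-dioxo-3-[(2E,6E)-3,7,11-trimethyldodeca-2,6,10-trien-1-yl]chroman-3-yl]propanoic acid | OC(=O)CC[C@@]1(C/C=C(\C)CC/C=C(\C)CCC=C(C)C)C(=O)Oc2ccccc2C1=O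
F3 | step 11 | 3-[(3S)-2,4-dioxo-3-[(2E,6E)-3,7,11-trimethyldodeca-2,6,10-trien-1-yl]chroman-3-yl]propanoyl chloride | ClC(=O)CC[C@@]1(C/C=C(\C)CC/C=C(\C)CCC=C(C)C)C(=O)Oc2ccccc2C1=O
F4 | step 11 | (5S,6Z)-5-(tert-butyldimethylsilyloxy)tetradec-6-ene-1,3-diyne | CCCCCCC/C=C\[C@H](O[Si](C)(C)C(C)(C)C)C#CC#C
F5 | step 11 | (3S)-3-[(8S,9Z)-8-(tert-butyldimethylsilyloxy)-3-oxoheptadec-9-ene-4,6-diyn-1-yl]-3-[(2E,6E)-3,7,11-trimethyldodeca-2,6,10-trien-1-yl]chromane-2,4-dione | CCCCCCC/C=C\[C@H](O[Si](C)(C)C(C)(C)C)C#CC#CC(=O)CC[C@@]1(C/C=C(\C)CC/C=C(\C)CCC=C(C)C)C(=O)Oc2ccccc2C1=O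
F6 | step 9 | 4-hydroxy-3-[(8S,9Z)-8-(tert-butyldimethylsilyloxy)-3-hydroxyheptadec-9-ene-4,6-diyn-1-yl]-2H-chromen-2-one (C3' epimers) | CCCCCCC/C=C\[C@H](O[Si](C)(C)C(C)(C)C)C#CC#CC(O)CCC1=C(O)c2ccccc2OC1=O
F7 | step 9 | 4-hydroxy-3-[(8S,9Z)-8-(tert-butyldimethylsilyloxy)-3-oxoheptadec-9-ene-4,6-diyn-1-yl]-2H-chromen-2-one | CCCCCCC/C=C\[C@H](O[Si](C)(C)C(C)(C)C)C#CC#CC(=O)CCC1=C(O)c2ccccc2OC1=O
F8 | step 7 | (6Z)-1-(trimethylsilyl)tetradec-6-ene-1,3-diyn-5-ol (racemic) | CCCCCCC/C=C\C(O)C#CC#C[Si](C)(C)C
F9 | step 7 | (6Z)-1-(trimethylsilyl)tetradec-6-ene-1,3-diyn-5-one | CCCCCCC/C=C\C(=O)C#CC#C[Si](C)(C)C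
F0 | step 8 | none | none
A1 | alternative 1 | ferulenol, 4-hydroxy-3-[(2E,6E)-3,7,11-trimethyldodeca-2,6,10-trien-1-yl]-2H-chromen-2-one | CC(C)=CCC/C(C)=C/CC/C(C)=C/CC1=C(O)c2ccccc2OC1=O
A2 | alternative 1 | falcarinolone, (8S,9Z)-8-hydroxyheptadeca-1,9-diene-4,6-diyn-3-one | CCCCCCC/C=C\[C@H](O)C#CC#CC(=O)C=C
A3 | alternative 2 | 2-[(8S,9Z)-8-hydroxy-3-oxoheptadec-9-ene-4,6-diyn-1-yl]-2-[(2E,6E)-3,7,11-trimethyldodeca-2,6,10-trien-1-yl]indane-1,3-dione | CCCCCCC/C=C\[C@H](O)C#CC#CC(=O)CCC1(C/C=C(\C)CC/C=C(\C)CCC=C(C)C)C(=O)c2ccccc2C1=O
A4 | alternative 2 | 3-[(8S,9Z)-8-hydroxy-3-oxoheptadec-9-ene-4,6-diyn-1-yl]-3-[(2E,6E)-3,7,11-trimethyldodeca-2,6,10-trien-1-yl]isochromane-1,4-dione (C3 unassigned) | CCCCCCC/C=C\[C@H](O)C#CC#CC(=O)CCC1(C/C=C(\C)CC/C=C(\C)CCC=C(C)C)OC(=O)c2ccccc2C1=O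
A5 | alternative 3 | 3-[(8S,9Z)-8-hydroxy-3-oxoheptadec-9-ene-4,6-diyn-1-yl]-4-[[(6E)-3,7,11-trimethyldodeca-1,6,10-trien-3-yl]oxy]-2H-chromen-2-one | CCCCCCC/C=C\[C@H](O)C#CC#CC(=O)CCC1=C(OC(C)(C=C)CC/C=C(\C)CCC=C(C)C)c2ccccc2OC1=O
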